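## The problem

Compound 44 is a resveratrol hexamer whose skeleton is read here as a chain of six aryl-bearing methines, C-1 to C-6: C-1, C-3 and C-6 each carry a 4-hydroxyphenyl group, while C-2, C-4 and C-5 carry the benzo rings (rings B, C and E) of three trans-2-(4-hydroxyphenyl)-3-(3,5-dihydroxyphenyl)-2,3-dihydrobenzofurans (units 1, 2 and 3). The pendant resorcinol ring of unit 1 (ring A) is bonded through an ortho carbon to C-1 and so closes a seven-membered ring (C-1, C-2, two carbons of ring B, furan C-3 of unit 1, two carbons of ring A); the pendant ring of unit 2 (ring D) is bonded to C-6 and closes an eight-membered ring (C-4, C-5, C-6, two carbons each of rings C and D, furan C-3 of unit 2); ring F of unit 3 stays free. There are twelve stereocentres: the six on the dihydrofurans are (2R,3R)-trans in all three units, so one enantiopure building block can serve three times. The six chain centres (1S,2S,3R,4R,5S,6S) have to be derived from these: furan C-3 of units 1 and 2 becomes a ring-fusion methine that can steer C-1 or C-6 across ring A or D, and each further chain centre can then be set from its neighbour. Fifteen phenols must travel as ethers, and the three furan C-2–O bonds are para-alkoxybenzylic ethers that ionise in strong acid and would not survive hydrogenolysis. Every chain methine is benzylic, and a cation at C-1, C-3 or C-6 lies five or six atoms from an electron-rich arene C–H, so late Friedel–Crafts closures risk indane or tetralin formation. The feature that the plan exploits is that each benzofuran arene (rings B, C and E) is a 1,2,3,5-tetrasubstituted benzene: furan oxygen, furan C-3 and a chain methine on three neighbouring carbons, and one hydroxyl meta to the two outer ones. An ynol ether, an internal alkyne three atoms away and an alkoxyacetylene supply exactly these six carbons, so the arene and its furan ring can be closed together from an open chain in which furan C-2 and C-3 are already set.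

## Retrosynthesis

**44 from 43.** The fifteen O–H bonds are traced back to aryl ethers: twelve methyl ethers from the starting materials and three ethyl ethers that the arene-forming step leaves on rings B, C and E. One Lewis acid must cleave both kinds; nothing else in 43 is sensitive to it.

**43 from 42, 41 and 39 (C-1–H and C-1–aryl).** The anisyl group on C-1 is removed to leave the seven-ring ketone 41, with the tertiary alcohol 42 as the intermediate and the Grignard reagent 39 as the aryl source. The cation at C-1 is doubly benzylic and sits in the ring, so hydride is the only nucleophile it has to meet. The neighbouring cut, closing the seven-membered ring last by attack of ring A on a C-1 cation, is rejected because in the full molecule that cation is six atoms from a free C–H of ring C. The forward step must deliver hydride to the convex face of the tricycle, anti to the C-2 substituent.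

**41 from 38 and 39 (C-3–aryl).** The anisyl group on C-3 is cut as a conjugate addition of 39 to enone 38. This puts the aryl group on C-3 without ever making a cation there, which ring E would trap as an indane. The forward step needs facial control from C-4.

**38 from 34 and 31 (C-2=C-3).** This is the convergent cut. It divides the molecule into the seven-ring ketone 34 (two resveratrol units) and the eight-ring aldehyde 31 (four units). C-2 is the only enolisable carbon of 34 and C-3 is the aldehyde carbon of 31, so an aldol condensation is unambiguous. Cutting C-3–C-4 instead would need a nucleophile at C-4, which has no activating neighbour.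

**34 from 32 and 20 (ring A–C-1).** The aryl ketone bond is cut as a Friedel–Crafts acylation. The ortho carbon of ring A is the only nucleophilic position within reach of the arylacetic acid 32, and 32 is the benzylzinc reagent 20 plus CO2. This is simpler than building ring A on a preformed ring.

**31 from 30, 28 and 27 (C-3–C-4).** The aldehyde carbon is cut back to the eight-ring ketone 27 through the methylidene compound 28 and the alcohol 30. The ketone is what made the ring closure possible, and hydroboration lets H-4 be delivered under the influence of C-5.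

**27 from 25 (C-5–C-6).** The eight-membered ring is opened between C-5 and C-6. The cation at C-6 then hangs only on ring D, and the nucleophile is the enol of the C-4 ketone. The alternative, attack of ring D on a C-6 cation attached to C-5, would compete with five-ring closure onto ring C and is avoided. The forward step needs high dilution and one rotamer of the cation.

**25 from 24, 23, 21, 18, 20 and 7.**

- Ring D–C-6 is made from an aryllithium and 4-methoxybenzaldehyde 7; the aryl bromide 18 comes from regioselective bromination of aldehyde 17.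
- C-4–C-5 is made by adding the benzylzinc reagent 20 to the aldehyde of 18, giving 21.
- The methyl ether 24 only serves to oxidise the other carbinol selectively.

**17, 19 and 20 from 16 and 15.** Aldehyde 17, chloride 19 and, through 19, the zinc reagent 20 all derive from the benzylic alcohol 16, and one batch of 20 feeds both the eight-ring and the seven-ring half. Units 1, 2 and 3 are therefore the same compound, and the enantiomeric purity of 16 is multiplied when three copies are joined.

**15 from 13 and 14.** Three arene C–C bonds are cut: ring B (or C, E) and its furan ring are opened to the ynol ether–alkyne 13 and ethoxyacetylene 14. This replaces a substituted resorcinol starting material, a separate C–O ring closure and a regiocontrol problem on the arene by one cycloaddition on an open chain. The forward reaction has to tolerate an ynol ether in the tether and place the ethoxy group meta to both neighbours.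

**13 from 11, 8 and 9; 8 from 6 and 7; 6 from 5, 4, 1 and 2.** The ynol ether comes from the alcohol 8 and trichloroethylene 9 through the dichlorovinyl ether 11. The anti alcohol 8 comes from 4-methoxybenzaldehyde 7 and the allenylboronate 6. Boronate 6 is made, through alcohol 4 and carbonate 5, from 3,5-dimethoxybenzaldehyde 2 and silylated propargyl alcohol 1. The only absolute stereocontrol in the route is asked of the allenylboration.

## Roads not taken

**Alternative 1:** The seven-membered ring is cut at both aryl–carbon bonds of ring A. In the forward sense the aryne released by CsF from silyl triflate A2 inserts into the C(=O)–CH(CO2Me) bond of the 2-indanone keto ester A1 and gives the dibenzo-fused cycloheptanone ester A3.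

- Merits: ring A, the C-1 carbonyl and the seven-membered ring arrive in one step of a known type, and the methoxy group next to the aryne bond directs the regiochemistry.
- Weak points: A3 is racemic and contains none of the stereocentres of 44. The furan of unit 1 must still be built on the ester carbon and resolved, and nothing is transferable to units 2 and 3.
- Comparison: A3 corresponds to ketone 34 and is reached from simpler material with a better precedented key step; in that respect this road is superior. The chosen plan sets against it absolute configuration from step 4 and one building block (16) for all three units.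

**Alternative 2:** Ring E is cut at two of its C–C bonds. The diene A4 adds to the alkynyl ketone A5 on C-5 and the adduct aromatises to the aroylphenol A6.

- Merits: the regiochemistry of such diene–ynone cycloadditions is dependable, the new phenol comes out differentiated, and the ring-forming event is more certain than the ruthenium step.
- Weak points: it is placed after the whole pentameric core A5, with both medium rings, has been made. It builds one of three benzofuran arenes and no furan ring, and the last dihydrofuran with two stereocentres must then be made from the benzophenone A6 on the largest intermediate of the route.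
- Comparison: as a single step it is the safer one. The chosen plan closes arene and furan together, early and on a small molecule.

**Alternative 3:** The eight-membered ring is cut at C-6–ring D and C-6–C-5. The diazo compound A8 adds to the seven-ring ketone A7 under Sc(OTf)3 with a chiral N,N'-dioxide ligand, and migration of the dimethoxyaryl group gives the eight-ring ketone A9.

- Merits: the eight-membered ring and the C-6 stereocentre form in one catalyst-controlled step. A7 would be available by the same acylation as 34. Control at C-6 by a catalyst is better than the substrate-controlled closure of step 17.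
- Weak points: the carbonyl ends on C-5. Ring E with its furan would then have to be brought in as a nucleophile, and the resulting tertiary alcohol deoxygenated at a carbon whose cation is not stabilised. The di-ortho-substituted aryl ketone is a reluctant partner, and A8 is an unstabilised diazo compound.
- Comparison: the chosen plan keeps the C-5 arene attached from the start (the benzylic carbon of 20 becomes C-5), so unit 3 is the common building block; it pays for this with a ring closure steered by conformation.

Key step: step 7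

## Abbreviations and remark

Remark on the chemistry: the ethyl ethers that stem from ethoxyacetylene are treated as ordinary phenol protection, on the assumption that BBr3 cleaves them together with the methyl ethers.

- [DBF] = (2R,3R)-3-(3,5-dimethoxyphenyl)-6-ethoxy-2-(4-methoxyphenyl)-2,3-dihydro-1-benzofuran-4-yl (trans).
- [Br-DBF] = the same group with bromine on C-2 of the dimethoxyphenyl ring. The spatial arrangement is unchanged; the descriptor at furan C-3 becomes S only because bromine raises the rank of that aryl group.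
- "H-3 of unit n" = the hydrogen on C-3 of the furan of unit n.

## Route

Step 1
Reactants: 1 tert-butyldimethyl(prop-2-yn-1-yloxy)silane; 2 3,5-dimethoxybenzaldehyde
Product: 4 rac-4-(tert-butyldimethylsilyloxy)-1-(3,5-dimethoxyphenyl)but-2-yn-1-ol, via lithium acetylide 3 (not isolated)
Conditions: n-BuLi, THF, −78 °C; then 2, −78 → 0 °C; aq. NH4Cl
Reagents that add atoms: none
Why: Addition of a lithium acetylide to an aryl aldehyde. The racemic alcohol suffices because the stereochemistry is set in step 4.

Step 2
Reactants: 4 rac-propargylic alcohol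
Product: 5 rac-4-(tert-butyldimethylsilyloxy)-1-(3,5-dimethoxyphenyl)but-2-yn-1-yl methyl carbonate
Conditions: ClCO2Me, pyridine, CH2Cl2, 0 °C
Reagents that add atoms: methyl chloroformate, COC(=O)Cl
Why: Acylation of the secondary alcohol gives the leaving group for the borylation. The meta-methoxy groups do not favour ionisation, so the carbonate should be stable.

Step 3
Reactants: 5 propargylic carbonate
Product: 6 rac-allenylboronate tert-butyl{[4-(3,5-dimethoxyphenyl)-2-(pinacolatoboryl)buta-2,3-dien-1-yl]oxy}dimethylsilane
Conditions: B2pin2, CuCl (5 mol%), NaOtBu (5 mol%), Xantphos (5 mol%), THF, rt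
Reagents that add atoms: bis(pinacolato)diboron, CC1(C)OB(OC1(C)C)B1OC(C)(C)C(C)(C)O1
Why: Copper-catalysed borylative SN2' substitution of a propargylic carbonate. The boryl copper species adds to the alkyne carbon remote from the leaving group and carbonate is expelled, giving the allenylboronate.

Step 4
Reactants: 6 rac-allenylboronate; 7 4-methoxybenzaldehyde
Product: 8 (1R,2R)-5-(tert-butyldimethylsilyloxy)-2-(3,5-dimethoxyphenyl)-1-(4-methoxyphenyl)pent-3-yn-1-ol (anti)
Conditions: 6 in excess (2.5 equiv), (R)-TRIP phosphoric acid (10 mol%; the antipode if the sense of induction is opposite), 4 Å MS, toluene, −20 °C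
Reagents that add atoms: none
Why: Chiral phosphoric acid-catalysed allenylboration through a closed six-membered transition state, run as a kinetic resolution of the racemic boronate. The catalyst selects the Re face of 7 (C-1, R) and only the matched allene enantiomer reacts quickly, its axis fixing C-2 (R); the equatorial aldehyde aryl group gives the anti relationship.

Step 5
Reactants: 8 anti alcohol; 9 trichloroethylene
Product: 11 (E)-1,2-dichlorovinyl ether of 8, via dichloroacetylene 10 (not isolated)
Conditions: KH (2.2 equiv), THF, 0 °C; then 9, −50 °C → rt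
Reagents that add atoms: none
Why: The potassium alkoxide adds to dichloroacetylene generated in the flask from trichloroethylene, and trans protonation gives the (E)-dichlorovinyl ether. Low temperature limits isomerisation at the propargylic C–H.

Step 6
Reactants: 11 dichlorovinyl ether
Product: 13 tert-butyl{[(4R,5R)-4-(3,5-dimethoxyphenyl)-5-(ethynyloxy)-5-(4-methoxyphenyl)pent-2-yn-1-yl]oxy}dimethylsilane, via lithium alkynyl ether 12 (not isolated)
Conditions: n-BuLi (2.4 equiv), THF, −78 → −40 °C; then MeOH, −78 °C
Reagents that add atoms: none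
Why: Elimination of HCl to the chloroalkynyl ether, chlorine–lithium exchange and protonation give the terminal ynol ether. Neither stereocentre is involved.

Step 7
Reactants: 13 ynol ether–alkyne; 14 ethoxyacetylene
Product: 15 tert-butyl([DBF]methoxy)dimethylsilane
Conditions: Cp*RuCl(cod) (10 mol%), ClCH2CH2Cl, rt; 13 added slowly to the catalyst and an excess of 14
Reagents that add atoms: none
Why: Proposed new method: Cp*RuCl(cod), a complex of divalent ruthenium, should couple the ynol ether and the internal alkyne of 13 oxidatively to a ruthenacyclopentadiene of tetravalent ruthenium, after which ethoxyacetylene inserts and reductive elimination releases the benzene ring; the closest known reaction is the Cp*RuCl(cod)-catalysed [2+2+2] cycloaddition of unsymmetrical 1,6-diynes with terminal alkynes, where an ynol ether inside the tether has not been tried. The dihydrofuran closes in the oxidative coupling, by bond formation between the oxygen-bearing ynol ether carbon and the internal-alkyne carbon that carries the CH(aryl) group, across the three-atom C–C–O tether; the benzene ring closes by alkyne insertion and reductive elimination. Three arene C–C bonds and two rings form and no stereocentre is created: furan C-2 and C-3 are sp3 spectators from step 4, and the anti chain maps onto the trans ring. The reaction is a pure addition, so every atom of 13 and of one molecule of 14 is retained in 15. The selectivity needed is regiochemical: the ethoxy-bearing carbon must bond to the unsubstituted ynol ether terminus, which is expected because the substituted α-carbon of the metallacycle (bearing CH2OSi) repels the substituted alkyne carbon, the usual meta preference of this catalyst. Cross-cycloaddition over diyne dimerisation and trimerisation of 14 is secured by slow addition of 13 to an excess of 14. Room temperature is kept because benzyl alkynyl ethers rearrange sigmatropically on heating.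

Step 8
Reactants: 15 silyl ether
Product: 16 [DBF]methanol
Conditions: Bu4NF, THF, 0 °C
Reagents that add atoms: none
Why: Fluoride cleaves the primary silyl ether; nothing else in 15 is fluoride-labile.

Step 9
Reactants: 16 benzylic alcohol
Product: 17 [DBF]carbaldehyde
Conditions: Dess–Martin periodinane, NaHCO3, CH2Cl2, rt
Reagents that add atoms: none
Why: Buffered Dess–Martin oxidation of a primary benzylic alcohol stops at the aldehyde and leaves the benzylic ether untouched.

Step 10
Reactants: 17 aldehyde
Product: 18 [Br-DBF]carbaldehyde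
Conditions: N-bromosuccinimide (1.0 equiv), MeCN, −20 °C
Reagents that add atoms: N-bromosuccinimide, O=C1CCC(=O)N1Br
Why: Electrophilic bromination goes para to a methoxy group of the most electron-rich ring. The benzofuran arene is deactivated by the formyl group, the anisyl ring has only one donor, and the two ortho positions of the dimethoxyphenyl ring are equivalent by rotation.

Step 11
Reactants: 16 benzylic alcohol
Product: 19 [DBF]methyl chloride
Conditions: PPh3, N-chlorosuccinimide, THF, 0 °C → rt
Reagents that add atoms: N-chlorosuccinimide, O=C1CCC(=O)N1Cl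
Why: Appel-type chlorination of a primary benzylic alcohol under neutral conditions.

Step 12
Reactants: 19 [DBF]methyl chloride
Product: 20 [DBF]methylzinc chloride (LiCl adduct, obtained and kept as a titrated THF solution)
Conditions: Zn dust (1.5 equiv), LiCl (1.5 equiv), THF, rt; solution decanted from the excess zinc and titrated with I2
Reagents that add atoms: zinc, [Zn]
Why: Direct insertion of zinc into a primary benzylic chloride in the presence of LiCl gives a soluble benzylzinc chloride with little Wurtz homocoupling. The reagent tolerates the aryl ethers and is stable in solution, so one batch serves steps 13 and 21.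

Step 13
Reactants: 20 [DBF]methylzinc chloride; 18 bromo aldehyde
Product: 21 1-[Br-DBF]-2-[DBF]ethan-1-ol (both carbinol epimers)
Conditions: MgCl2 (1 equiv), THF, 0 °C → rt; aq. NH4Cl
Reagents that add atoms: none
Why: MgCl2 promotes the addition of the benzylzinc reagent to the aldehyde (C-4–C-5 bond), and the organozinc leaves the aryl bromide untouched. The carbinol configuration is irrelevant because it is oxidised in step 16.

Step 14
Reactants: 21 bromo alcohol; 7 4-methoxybenzaldehyde
Product: 23 diol in which ring D carries CH(OH)(4-methoxyphenyl) in place of bromine (epimers at both carbinols), via aryllithium alkoxide 22 (not isolated)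
Conditions: NaH, THF, 0 °C; t-BuLi (2.1 equiv), −78 °C; then 7, −78 °C
Reagents that add atoms: none
Why: The alkoxide protects the free hydroxyl, bromine–lithium exchange at −78 °C is faster than any deprotonation, and the aryllithium adds to the aldehyde (ring D–C-6 bond). The new carbinol centre is ionised in step 17.

Step 15
Reactants: 23 diol
Product: 24 methyl ether of 23 at the diarylmethyl carbinol (C-6)
Conditions: MeOH, pyridinium p-toluenesulfonate (cat.), CH2Cl2, rt
Reagents that add atoms: methanol, CO
Why: Only the doubly benzylic carbinol, stabilised by three methoxy groups, ionises under mild acid (SN1 etherification). The other alcohol, flanked by meta-oxygenated arenes, does not.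

Step 16
Reactants: 24 hydroxy ether
Product: 25 1-aryl-2-[DBF]ethan-1-one (C-4 ketone) bearing the C-6 methyl ether
Conditions: Dess–Martin periodinane, NaHCO3, CH2Cl2, rt
Reagents that add atoms: none
Why: Buffered Dess–Martin oxidation of the remaining secondary alcohol gives the deoxybenzoin-type ketone and leaves the diarylmethyl ether intact.

Step 17
Reactants: 25 keto ether
Product: 27 eight-ring ketone (C-4 C=O; H-6 cis to H-3 of unit 2; H-5 trans to H-6), via silyl enol ether 26 (not isolated)
Conditions: Et3N (1.5 equiv), Me3SiOTf (2.5 equiv), CH2Cl2 (0.005 M), −78 → −20 °C; aq. NaHCO3; then DBU, CH2Cl2, rt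
Reagents that add atoms: none
Why: The ketone is silylated at its only enolisable carbon (C-5), the silyl triflate ionises the diarylmethyl ether, and an intramolecular SN1 alkylation of the enol ether (Mukaiyama type) closes the eight-membered ring at high dilution. The cation should place its anisyl group beside the ortho methoxy group and its hydrogen beside the bulky ring-fusion methine, and the tether reaches only one face, so H-6 should end cis to H-3 of unit 2. DBU then equilibrates the enolisable C-5 so that ring E is trans to the C-6 aryl group.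

Step 18
Reactants: 27 eight-ring ketone
Product: 28 C-4 methylidene analogue of 27
Conditions: Cp2TiMe2, toluene, 70 °C, dark
Reagents that add atoms: dimethyltitanocene, C[Ti](C)(C1C=CC=C1)C1C=CC=C1
Why: Titanium methylidene olefination (Tebbe–Petasis type) is non-basic and should methylenate the hindered, easily enolised α-aryl ketone without touching C-5.

Step 19
Reactants: 28 alkene
Product: 30 C-4 hydroxymethyl compound (H-4 cis to H-5), via alkylborane 29 (not isolated)
Conditions: BH3·SMe2, THF, 0 °C → rt; then NaOH, H2O2, 0 °C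
Reagents that add atoms: hydrogen peroxide, OO
Why: Anti-Markovnikov hydroboration–oxidation of a 1,1-disubstituted alkene. Borane should add to the face opposite the neighbouring ring E on C-5, so H-4 is delivered trans to that arene and the new CH2OH (C-3) ends cis to it.

Step 20
Reactants: 30 primary alcohol
Product: 31 eight-ring aldehyde (C-3 = CHO on C-4)
Conditions: Dess–Martin periodinane, NaHCO3, CH2Cl2, 0 °C
Reagents that add atoms: none
Why: Buffered Dess–Martin oxidation gives the α-aryl aldehyde without base, so C-4 should not epimerise; the aldehyde is used at once.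

Step 21
Reactants: 20 [DBF]methylzinc chloride
Product: 32 [DBF]acetic acid
Conditions: MgCl2 (1 equiv), CO2 (1 atm), THF, rt; 1 M HCl
Reagents that add atoms: carbon dioxide, O=C=O
Why: MgCl2-promoted carboxylation of the benzylzinc reagent gives the arylacetic acid after acidification; the new carbon becomes C-1.

Step 22
Reactants: 32 arylacetic acid
Product: 34 seven-ring ketone (C-1 C=O on ring A; C-2 CH2 on ring B), via mixed anhydride 33 (not isolated)
Conditions: (CF3CO)2O, CF3CO2H (cat.), CH2Cl2, 0 °C → rt
Reagents that add atoms: none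
Why: Intramolecular Friedel–Crafts acylation through the mixed anhydride. The only position within reach is the ortho carbon of the dimethoxyphenyl ring, activated ortho and para by two methoxy groups, as in the classical route to dibenzosuberones. No stereocentre is touched.

Step 23
Reactants: 34 seven-ring ketone; 31 eight-ring aldehyde
Product: 38 (E)-enone joining both halves through C-2=C-3, via lithium enolate 35 (not isolated), via lithium aldolate 36 (not isolated), via aldol mesylate 37 (not isolated)
Conditions: LiN(i-Pr)2 (LDA), THF, −78 °C; 31, −78 °C; then MeSO2Cl, Et3N, −78 → 0 °C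
Reagents that add atoms: none
Why: Directed aldol addition of the only possible enolate to the α-branched aldehyde at −78 °C, then mesylation and E1cB elimination (aldol condensation). The (E)-enone, with the C-4 substituent away from the carbonyl, is expected, and the low temperature and weak amine base should leave C-4 untouched.

Step 24
Reactants: 38 enone; 39 4-methoxyphenylmagnesium bromide
Product: 41 seven-ring ketone with (3R)-C-3 bearing 4-methoxyphenyl (H-2 cis to H-3 of unit 1), via silyl enol ether 40 (not isolated)
Conditions: 39 in excess (3 equiv), CuBr·SMe2 (0.2 equiv), Me3SiCl (3 equiv), THF, −78 → −30 °C; then Bu4NF, AcOH, THF, −78 °C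
Reagents that add atoms: none
Why: Copper-catalysed conjugate addition of the aryl Grignard reagent, accelerated by the silyl chloride. In the conformer that minimises allylic strain (H-4 in the enone plane) the aryl group should add anti to the branched C-5 and give (3S)-40. Fluoride and acetic acid then protonate C-2 from the open convex face of the tricycle, the face that carries H-3 of unit 1.

Step 25
Reactants: 41 ketone; 39 4-methoxyphenylmagnesium bromide
Product: 42 tertiary alcohol (C-1 bearing OH and 4-methoxyphenyl)
Conditions: 39 in excess (5 equiv), CeCl3 (dried, 5 equiv), THF, −78 → 0 °C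
Reagents that add atoms: none
Why: The organocerium reagent adds to hindered, enolisable ketones where the Grignard reagent alone would deprotonate. The carbinol configuration is irrelevant because C-1 is ionised next.

Step 26
Reactants: 42 tertiary alcohol
Product: 43 pentadeca-O-alkyl ether of 44 (1S,2S,3R,4R,5S,6S)
Conditions: Et3SiH (10 equiv), CF3CO2H (5 equiv), CH2Cl2, −40 → 0 °C
Reagents that add atoms: none
Why: Ionic hydrogenation: the tertiary diaryl carbinol ionises at low temperature and the silane delivers hydride to the doubly benzylic cation from the convex face, anti to the C-2 substituent, so H-1 ends cis to H-2. If the cation equilibrates with the C-1=C-2 alkene, C-2 is reprotonated from the same face. The cation forms far more readily than the furan C–O bonds ionise.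

Step 27
Reactants: 43 pentadeca-O-alkyl ether
Product: 44 target hexamer CNP0184494.1
Conditions: BBr3 (45 equiv), CH2Cl2, −78 °C → rt; MeOH, then H2O
Reagents that add atoms: none
Why: Boron tribromide cleaves the twelve methyl and three ethyl aryl ethers. The hydrocarbon framework carries no other Lewis-basic or reducible group, and no stereocentre is epimerisable under these conditions.

## Compound list

1 | tert-butyldimethyl(prop-2-yn-1-yloxy)silane | C#CCO[Si](C)(C)C(C)(C)C | starting material
2 | 3,5-dimethoxybenzaldehyde | COc1cc(C=O)cc(OC)c1 | starting material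
3 | [3-(tert-butyldimethylsilyloxy)prop-1-yn-1-yl]lithium | [Li]C#CCO[Si](C)(C)C(C)(C)C | intermediate (not isolated)
4 | rac-4-(tert-butyldimethylsilyloxy)-1-(3,5-dimethoxyphenyl)but-2-yn-1-ol | COc1cc(cc(OC)c1)C(O)C#CCO[Si](C)(C)C(C)(C)C | intermediate
5 | rac-4-(tert-butyldimethylsilyloxy)-1-(3,5-dimethoxyphenyl)but-2-yn-1-yl methyl carbonate | COC(=O)OC(C#CCO[Si](C)(C)C(C)(C)C)c1cc(OC)cc(OC)c1 | intermediate
6 | rac-tert-butyl{[4-(3,5-dimethoxyphenyl)-2-(4,4,5,5-tetramethyl-1,3,2-dioxaborolan-2-yl)buta-2,3-dien-1-yl]oxy}dimethylsilane | COc1cc(C=C=C(CO[Si](C)(C)C(C)(C)C)B2OC(C)(C)C(C)(C)O2)cc(OC)c1 | intermediate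
7 | 4-methoxybenzaldehyde | COc1ccc(C=O)cc1 | starting material
8 | (1R,2R)-5-(tert-butyldimethylsilyloxy)-2-(3,5-dimethoxyphenyl)-1-(4-methoxyphenyl)pent-3-yn-1-ol (anti) | CC(C)(C)[Si](C)(C)OCC#C[C@@H](c1cc(OC)cc(OC)c1)[C@H](c1ccc(OC)cc1)O | intermediate
9 | trichloroethylene | ClC=C(Cl)Cl | starting material
10 | dichloroacetylene | ClC#CCl | intermediate (not isolated)
11 | tert-butyl{[(4R,5R)-5-[(E)-1,2-dichloroethenyloxy]-4-(3,5-dimethoxyphenyl)-5-(4-methoxyphenyl)pent-2-yn-1-yl]oxy}dimethylsilane | CC(C)(C)[Si](C)(C)OCC#C[C@@H](c1cc(OC)cc(OC)c1)[C@H](c1ccc(OC)cc1)O/C(Cl)=C\Cl | intermediate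
12 | lithium acetylide of 13 (lithium on the ynol ether terminus) | CC(C)(C)[Si](C)(C)OCC#C[C@@H](c1cc(OC)cc(OC)c1)[C@H](c1ccc(OC)cc1)OC#C[Li] | intermediate (not isolated)
13 | tert-butyl{[(4R,5R)-4-(3,5-dimethoxyphenyl)-5-(ethynyloxy)-5-(4-methoxyphenyl)pent-2-yn-1-yl]oxy}dimethylsilane | CC(C)(C)[Si](C)(C)OCC#C[C@@H](c1cc(OC)cc(OC)c1)[C@H](c1ccc(OC)cc1)OC#C | intermediate
14 | ethoxyacetylene | CCOC#C | starting material
15 | tert-butyl{[(2R,3R)-3-(3,5-dimethoxyphenyl)-6-ethoxy-2-(4-methoxyphenyl)-2,3-dihydro-1-benzofuran-4-yl]methoxy}dimethylsilane (trans) | CC(C)(C)[Si](C)(C)OCc1cc(OCC)cc2c1[C@@H](c1cc(OC)cc(OC)c1)[C@H](c1ccc(OC)cc1)O2 | intermediate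
16 | [DBF]methanol | OCc1cc(OCC)cc2c1[C@@H](c1cc(OC)cc(OC)c1)[C@H](c1ccc(OC)cc1)O2 | intermediate
17 | (2R,3R)-3-(3,5-dimethoxyphenyl)-6-ethoxy-2-(4-methoxyphenyl)-2,3-dihydro-1-benzofuran-4-carbaldehyde | O=Cc1cc(OCC)cc2c1[C@@H](c1cc(OC)cc(OC)c1)[C@H](c1ccc(OC)cc1)O2 | intermediate
18 | (2R,3S)-3-(2-bromo-3,5-dimethoxyphenyl)-6-ethoxy-2-(4-methoxyphenyl)-2,3-dihydro-1-benzofuran-4-carbaldehyde (trans, same spatial arrangement as 17) | O=Cc1cc(OCC)cc2c1[C@@H](c1cc(OC)cc(OC)c1Br)[C@H](c1ccc(OC)cc1)O2 | intermediate
19 | (2R,3R)-4-(chloromethyl)-3-(3,5-dimethoxyphenyl)-6-ethoxy-2-(4-methoxyphenyl)-2,3-dihydro-1-benzofuran | ClCc1cc(OCC)cc2c1[C@@H](c1cc(OC)cc(OC)c1)[C@H](c1ccc(OC)cc1)O2 | intermediate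
20 | [DBF]methylzinc chloride (LiCl adduct, THF solution) | Cl[Zn]Cc1cc(OCC)cc2c1[C@@H](c1cc(OC)cc(OC)c1)[C@H](c1ccc(OC)cc1)O2 | intermediate
21 | 1-[Br-DBF]-2-[DBF]ethan-1-ol (carbinol epimers) | OC(Cc1cc(OCC)cc2c1[C@@H](c1cc(OC)cc(OC)c1)[C@H](c1ccc(OC)cc1)O2)c1cc(OCC)cc2c1[C@@H](c1cc(OC)cc(OC)c1Br)[C@H](c1ccc(OC)cc1)O2 | intermediate
22 | sodium alkoxide of 21 with lithium in place of bromine | [Na]OC(Cc1cc(OCC)cc2c1[C@@H](c1cc(OC)cc(OC)c1)[C@H](c1ccc(OC)cc1)O2)c1cc(OCC)cc2c1[C@@H](c1cc(OC)cc(OC)c1[Li])[C@H](c1ccc(OC)cc1)O2 | intermediate (not isolated)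
23 | diol: 21 with CH(OH)(4-methoxyphenyl) in place of bromine (epimers at both carbinols) | OC(Cc1cc(OCC)cc2c1[C@@H](c1cc(OC)cc(OC)c1)[C@H](c1ccc(OC)cc1)O2)c1cc(OCC)cc2c1[C@@H](c1cc(OC)cc(OC)c1C(O)c1ccc(OC)cc1)[C@H](c1ccc(OC)cc1)O2 | intermediate
24 | 23 with the diarylmethyl hydroxyl as methyl ether | OC(Cc1cc(OCC)cc2c1[C@@H](c1cc(OC)cc(OC)c1)[C@H](c1ccc(OC)cc1)O2)c1cc(OCC)cc2c1[C@@H](c1cc(OC)cc(OC)c1C(OC)c1ccc(OC)cc1)[C@H](c1ccc(OC)cc1)O2 | intermediate
25 | ketone from 24 (C-4 C=O, C-5 CH2, C-6 CH(OMe)(4-methoxyphenyl) on ring D) | O=C(Cc1cc(OCC)cc2c1[C@@H](c1cc(OC)cc(OC)c1)[C@H](c1ccc(OC)cc1)O2)c1cc(OCC)cc2c1[C@@H](c1cc(OC)cc(OC)c1C(OC)c1ccc(OC)cc1)[C@H](c1ccc(OC)cc1)O2 | intermediate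
26 | trimethylsilyl enol ether of 25 (C-4=C-5) | C[Si](C)(C)OC(=Cc1cc(OCC)cc2c1[C@@H](c1cc(OC)cc(OC)c1)[C@H](c1ccc(OC)cc1)O2)c1cc(OCC)cc2c1[C@@H](c1cc(OC)cc(OC)c1C(OC)c1ccc(OC)cc1)[C@H](c1ccc(OC)cc1)O2 | intermediate (not isolated)
27 | eight-ring ketone: C-4 C=O on ring C, C-5 (H, ring E of unit 3), C-6 (H, 4-methoxyphenyl) on ring D; H-6 cis to H-3 of unit 2, H-5 trans to H-6 | O=C1c2cc(OCC)cc3c2[C@@H](c2cc(OC)cc(OC)c2[C@H](c2ccc(OC)cc2)[C@H]1c1cc(OCC)cc2c1[C@@H](c1cc(OC)cc(OC)c1)[C@H](c1ccc(OC)cc1)O2)[C@H](c1ccc(OC)cc1)O3 | intermediate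
28 | 27 with C=CH2 in place of C=O at C-4 | C=C1c2cc(OCC)cc3c2[C@@H](c2cc(OC)cc(OC)c2[C@H](c2ccc(OC)cc2)[C@H]1c1cc(OCC)cc2c1[C@@H](c1cc(OC)cc(OC)c1)[C@H](c1ccc(OC)cc1)O2)[C@H](c1ccc(OC)cc1)O3 | intermediate
29 | alkylborane: C-4 (H) bearing CH2BH2, H-4 cis to H-5 | BC[C@H]1c2cc(OCC)cc3c2[C@@H](c2cc(OC)cc(OC)c2[C@H](c2ccc(OC)cc2)[C@H]1c1cc(OCC)cc2c1[C@@H](c1cc(OC)cc(OC)c1)[C@H](c1ccc(OC)cc1)O2)[C@H](c1ccc(OC)cc1)O3 | intermediate (not isolated)
30 | eight-ring primary alcohol: C-4 (H) bearing CH2OH, H-4 cis to H-5 | OC[C@H]1c2cc(OCC)cc3c2[C@@H](c2cc(OC)cc(OC)c2[C@H](c2ccc(OC)cc2)[C@H]1c1cc(OCC)cc2c1[C@@H](c1cc(OC)cc(OC)c1)[C@H](c1ccc(OC)cc1)O2)[C@H](c1ccc(OC)cc1)O3 | intermediate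
31 | eight-ring aldehyde: C-4 (H) bearing CHO (C-3) | O=C[C@H]1c2cc(OCC)cc3c2[C@@H](c2cc(OC)cc(OC)c2[C@H](c2ccc(OC)cc2)[C@H]1c1cc(OCC)cc2c1[C@@H](c1cc(OC)cc(OC)c1)[C@H](c1ccc(OC)cc1)O2)[C@H](c1ccc(OC)cc1)O3 | intermediate
32 | [DBF]acetic acid | OC(=O)Cc1cc(OCC)cc2c1[C@@H](c1cc(OC)cc(OC)c1)[C@H](c1ccc(OC)cc1)O2 | intermediate
33 | mixed anhydride of 32 with trifluoroacetic acid | FC(F)(F)C(=O)OC(=O)Cc1cc(OCC)cc2c1[C@@H](c1cc(OC)cc(OC)c1)[C@H](c1ccc(OC)cc1)O2 | intermediate (not isolated)
34 | seven-ring ketone: C-1 C=O bonded to the ortho carbon of ring A, C-2 CH2 on ring B, trans-dihydrofuran of unit 1 fused | O=C2c3c(OC)cc(OC)cc3[C@@H]3c4c(cc(OCC)cc4C2)O[C@H]3c2ccc(OC)cc2 | intermediate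
35 | lithium enolate of 34 (C-1=C-2) | [Li]OC=2c3c(OC)cc(OC)cc3[C@@H]3c4c(cc(OCC)cc4C=2)O[C@H]3c2ccc(OC)cc2 | intermediate (not isolated)
36 | lithium aldolate: C-2 of 34 bonded to C-3 (CH–OLi) of 31 (epimers at C-2 and C-3) | O=C2c3c(OC)cc(OC)cc3[C@@H]3c4c(cc(OCC)cc4C2C(O[Li])[C@H]2c4cc(OCC)cc5c4[C@@H](c4cc(OC)cc(OC)c4[C@H](c4ccc(OC)cc4)[C@H]2c2cc(OCC)cc4c2[C@@H](c2cc(OC)cc(OC)c2)[C@H](c2ccc(OC)cc2)O4)[C@H](c2ccc(OC)cc2)O5)O[C@H]3c2ccc(OC)cc2 | intermediate (not isolated)
37 | methanesulfonate of the aldol (C-3 OMs) | O=C2c3c(OC)cc(OC)cc3[C@@H]3c4c(cc(OCC)cc4C2C(OS(C)(=O)=O)[C@H]2c4cc(OCC)cc5c4[C@@H](c4cc(OC)cc(OC)c4[C@H](c4ccc(OC)cc4)[C@H]2c2cc(OCC)cc4c2[C@@H](c2cc(OC)cc(OC)c2)[C@H](c2ccc(OC)cc2)O4)[C@H](c2ccc(OC)cc2)O5)O[C@H]3c2ccc(OC)cc2 | intermediate (not isolated)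
38 | (E)-enone: seven-ring ketone with exocyclic C-2=C-3 double bond to C-4 of the eight-ring unit | O=C2c3c(OC)cc(OC)cc3[C@@H]3c4c(cc(OCC)cc4/C2=C\[C@H]2c4cc(OCC)cc5c4[C@@H](c4cc(OC)cc(OC)c4[C@H](c4ccc(OC)cc4)[C@H]2c2cc(OCC)cc4c2[C@@H](c2cc(OC)cc(OC)c2)[C@H](c2ccc(OC)cc2)O4)[C@H](c2ccc(OC)cc2)O5)O[C@H]3c2ccc(OC)cc2 | intermediate
39 | 4-methoxyphenylmagnesium bromide | COc1ccc([Mg]Br)cc1 | starting material
40 | trimethylsilyl enol ether (C-1=C-2) of 41, (3S) | C[Si](C)(C)OC=2c3c(OC)cc(OC)cc3[C@@H]3c4c(cc(OCC)cc4C=2[C@H](c2ccc(OC)cc2)[C@H]2c4cc(OCC)cc5c4[C@@H](c4cc(OC)cc(OC)c4[C@H](c4ccc(OC)cc4)[C@H]2c2cc(OCC)cc4c2[C@@H](c2cc(OC)cc(OC)c2)[C@H](c2ccc(OC)cc2)O4)[C@H](c2ccc(OC)cc2)O5)O[C@H]3c2ccc(OC)cc2 | intermediate (not isolated)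
41 | seven-ring ketone bearing on C-2 the (3R)-CH(4-methoxyphenyl) group bonded to C-4 of the eight-ring unit; H-2 cis to H-3 of unit 1 | O=C2c3c(OC)cc(OC)cc3[C@@H]3c4c(cc(OCC)cc4[C@H]2[C@H](c2ccc(OC)cc2)[C@H]2c4cc(OCC)cc5c4[C@@H](c4cc(OC)cc(OC)c4[C@H](c4ccc(OC)cc4)[C@H]2c2cc(OCC)cc4c2[C@@H](c2cc(OC)cc(OC)c2)[C@H](c2ccc(OC)cc2)O4)[C@H](c2ccc(OC)cc2)O5)O[C@H]3c2ccc(OC)cc2 | intermediate
42 | tertiary alcohol: 41 with C-1 bearing OH and 4-methoxyphenyl (C-1 configuration not defined) | COc1ccc(C2(O)c3c(OC)cc(OC)cc3[C@@H]3c4c(cc(OCC)cc4[C@H]2[C@H](c2ccc(OC)cc2)[C@H]2c4cc(OCC)cc5c4[C@@H](c4cc(OC)cc(OC)c4[C@H](c4ccc(OC)cc4)[C@H]2c2cc(OCC)cc4c2[C@@H](c2cc(OC)cc(OC)c2)[C@H](c2ccc(OC)cc2)O4)[C@H](c2ccc(OC)cc2)O5)O[C@H]3c2ccc(OC)cc2)cc1 | intermediate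
43 | pentadeca-O-alkyl ether of 44 (twelve methyl ethers; ethyl ethers on rings B, C and E) | COc1ccc([C@H]2c3c(OC)cc(OC)cc3[C@@H]3c4c(cc(OCC)cc4[C@H]2[C@H](c2ccc(OC)cc2)[C@H]2c4cc(OCC)cc5c4[C@@H](c4cc(OC)cc(OC)c4[C@H](c4ccc(OC)cc4)[C@H]2c2cc(OCC)cc4c2[C@@H](c2cc(OC)cc(OC)c2)[C@H](c2ccc(OC)cc2)O4)[C@H](c2ccc(OC)cc2)O5)O[C@H]3c2ccc(OC)cc2)cc1 | intermediate
44 | CNP0184494.1, resveratrol hexamer | Oc1ccc([C@H]2c3c(O)cc(O)cc3[C@@H]3c4c(cc(O)cc4[C@H]2[C@H](c2ccc(O)cc2)[C@H]2c4cc(O)cc5c4[C@@H](c4cc(O)cc(O)c4[C@H](c4ccc(O)cc4)[C@H]2c2cc(O)cc4c2[C@@H](c2cc(O)cc(O)c2)[C@H](c2ccc(O)cc2)O4)[C@H](c2ccc(O)cc2)O5)O[C@H]3c2ccc(O)cc2)cc1 | target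

## Step count and least certain steps

Total: 27 steps. Longest linear sequence: 23 steps (steps 1–10, 13–20 and 23–27; the path through steps 11 and 12 in place of 9 and 10 is equally long). Steps 21 and 22 form the side branch to ketone 34.

**Step 7 (key step, the only step marked as a proposed new method).** The electron-rich ynol ether may be diverted by ruthenium into vinylidene or ketene chemistry, or rearrange, before the metallacycle forms; oligomerisation of ethoxyacetylene may also outrun the cross reaction. The fallback uses known chemistry and moves the C–O bond formation after the arene synthesis. It sets out from 8: silylation with chloro(ethynyl)dimethylsilane and imidazole gives the ethynyl(dimethyl)silyl ether F1; cycloaddition of this silicon-tethered diyne with 14, under Cp*RuCl(cod) or RhCl(PPh3)3, gives the benzo-fused cyclic siloxane F2; Tamao–Fleming oxidation (H2O2, KF, KHCO3) gives the phenol alcohol F3; acid-catalysed cyclodehydration through the para-methoxybenzylic cation then closes the thermodynamically favoured trans-dihydrofuran, and the route is rejoined at 15.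

**Step 4.** The catalyst may discriminate poorly between the allene enantiomers, or anti selectivity may be low with an allenylboronate that is branched at the boron-bearing carbon; this would erode the enantiomeric purity on which all three units depend. The fallback introduces the hydroxymethyl group later, using the simpler boronate class. It sets out from 2: ethynylmagnesium bromide followed by methyl chloroformate gives rac-1-(3,5-dimethoxyphenyl)prop-2-yn-1-yl methyl carbonate F4; copper-catalysed borylation gives the monosubstituted allenylboronate F5; the same phosphoric acid-catalysed kinetic-resolution addition to 7 gives the terminal alkyne (1R,2S)-2-(3,5-dimethoxyphenyl)-1-(4-methoxyphenyl)but-3-yn-1-ol F6; its dianion (EtMgBr) with paraformaldehyde gives the diol F7; selective silylation of the primary hydroxyl returns to 8.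

**Step 17.** The cation may be captured intermolecularly or by ring F instead of the tethered enol ether, or closure may proceed through the other rotamer of the cation and give the wrong configuration at C-6. The fallback sets C-6 by protonation instead of C–C bond formation. It sets out from 23: Dess–Martin oxidation of both carbinols gives the diketone F8; intramolecular aldol condensation of the C-5 enolate onto the diaryl ketone (KOtBu, t-BuOH) gives the eight-ring enone F9; conjugate reduction with SmI2 and MeOH, followed by DBU, returns to 27.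

**Step 24.** The aryl copper species may add to the wrong face of the enone, or not at all at the hindered β-carbon, and the basic reagent may enolise towards C-4. The fallback replaces substrate control by catalyst control. It sets out from 38 and uses a rhodium-catalysed conjugate addition of 4-methoxyphenylboronic acid ([RhCl(C2H4)2]2, chiral diene ligand, KOH, dioxane/H2O). The rhodium enolate is protonated in the flask, and the route is rejoined at 41; no new compound is made (entry F0).

**Step 25.** The ketone is flanked by a di-ortho-substituted arene and a fully substituted carbon, so enolisation may win over addition even with cerium. The fallback avoids carbonyl addition. It sets out from 41: KN(SiMe3)2 and PhNTf2 give the enol triflate F10; Suzuki coupling with 4-methoxyphenylboronic acid (Pd(OAc)2, SPhos, K3PO4) gives the tetrasubstituted cyclic stilbene F11; under the conditions of step 26 this is protonated at C-2 and reduced at C-1 from the convex face, rejoining the route at 43.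

Further compounds

F1 | step 7 | ethynyl(dimethyl)silyl ether of 8 | CC(C)(C)[Si](C)(C)OCC#C[C@@H](c1cc(OC)cc(OC)c1)[C@H](c1ccc(OC)cc1)O[Si](C)(C)C#C
F2 | step 7 | benzo-fused six-membered cyclic siloxane (aryl–SiMe2–O) carrying CH2OSi(t-Bu)Me2 and OEt on the new arene | CC(C)(C)[Si](C)(C)OCc1cc(OCC)cc2c1[C@@H](c1cc(OC)cc(OC)c1)[C@H](c1ccc(OC)cc1)O[Si]2(C)C
F3 | step 7 | (1R,2R)-2-[2-(tert-butyldimethylsilyloxymethyl)-4-ethoxy-6-hydroxyphenyl]-2-(3,5-dimethoxyphenyl)-1-(4-methoxyphenyl)ethan-1-ol | CC(C)(C)[Si](C)(C)OCc1cc(OCC)cc(O)c1[C@@H](c1cc(OC)cc(OC)c1)[C@H](c1ccc(OC)cc1)O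
F4 | step 4 | rac-1-(3,5-dimethoxyphenyl)prop-2-yn-1-yl methyl carbonate | COC(=O)OC(C#C)c1cc(OC)cc(OC)c1
F5 | step 4 | rac-2-[3-(3,5-dimethoxyphenyl)propa-1,2-dien-1-yl]-4,4,5,5-tetramethyl-1,3,2-dioxaborolane | COc1cc(C=C=CB2OC(C)(C)C(C)(C)O2)cc(OC)c1
F6 | step 4 | (1R,2S)-2-(3,5-dimethoxyphenyl)-1-(4-methoxyphenyl)but-3-yn-1-ol | C#C[C@@H](c1cc(OC)cc(OC)c1)[C@H](c1ccc(OC)cc1)O
F7 | step 4 | (1R,2R)-2-(3,5-dimethoxyphenyl)-1-(4-methoxyphenyl)pent-3-yne-1,5-diol | OCC#C[C@@H](c1cc(OC)cc(OC)c1)[C@H](c1ccc(OC)cc1)O
F8 | step 17 | diketone: 25 with C(=O)(4-methoxyphenyl) on ring D in place of CH(OMe)(4-methoxyphenyl) | O=C(Cc1cc(OCC)cc2c1[C@@H](c1cc(OC)cc(OC)c1)[C@H](c1ccc(OC)cc1)O2)c1cc(OCC)cc2c1[C@@H](c1cc(OC)cc(OC)c1C(=O)c1ccc(OC)cc1)[C@H](c1ccc(OC)cc1)O2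
F9 | step 17 | eight-ring enone: 27 with a C-5=C-6 double bond | O=C1c2cc(OCC)cc3c2[C@@H](c2cc(OC)cc(OC)c2C(c2ccc(OC)cc2)=C1c1cc(OCC)cc2c1[C@@H](c1cc(OC)cc(OC)c1)[C@H](c1ccc(OC)cc1)O2)[C@H](c1ccc(OC)cc1)O3
F0 | step 24 | none | none
F10 | step 25 | enol triflate of 41 (C-1=C-2, OTf on C-1) | FC(F)(F)S(=O)(=O)OC=2c3c(OC)cc(OC)cc3[C@@H]3c4c(cc(OCC)cc4C=2[C@H](c2ccc(OC)cc2)[C@H]2c4cc(OCC)cc5c4[C@@H](c4cc(OC)cc(OC)c4[C@H](c4ccc(OC)cc4)[C@H]2c2cc(OCC)cc4c2[C@@H](c2cc(OC)cc(OC)c2)[C@H](c2ccc(OC)cc2)O4)[C@H](c2ccc(OC)cc2)O5)O[C@H]3c2ccc(OC)cc2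
F11 | step 25 | tetrasubstituted alkene: C-1=C-2 with 4-methoxyphenyl on C-1 | COc1ccc(cc1)C=2c3c(OC)cc(OC)cc3[C@@H]3c4c(cc(OCC)cc4C=2[C@H](c2ccc(OC)cc2)[C@H]2c4cc(OCC)cc5c4[C@@H](c4cc(OC)cc(OC)c4[C@H](c4ccc(OC)cc4)[C@H]2c2cc(OCC)cc4c2[C@@H](c2cc(OC)cc(OC)c2)[C@H](c2ccc(OC)cc2)O4)[C@H](c2ccc(OC)cc2)O5)O[C@H]3c2ccc(OC)cc2
A1 | alternative 1 | methyl 7-(benzyloxy)-5-methoxy-2-oxo-2,3-dihydro-1H-indene-1-carboxylate | COC(=O)C1C(=O)Cc2cc(OC)cc(OCc3ccccc3)c21
A2 | alternative 1 | 3,5-dimethoxy-2-(trimethylsilyl)phenyl trifluoromethanesulfonate | COc1cc(OC)c([Si](C)(C)C)c(OS(=O)(=O)C(F)(F)F)c1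
A3 | alternative 1 | dibenzo-fused cycloheptanone ester (racemic) | COC(=O)C1c2cc(OC)cc(OC)c2C(=O)Cc2cc(OC)cc(OCc3ccccc3)c21
A4 | alternative 2 | 1,1-dimethoxy-3-(trimethylsilyloxy)buta-1,3-diene | COC(OC)=CC(=C)O[Si](C)(C)C
A5 | alternative 2 | pentameric core bearing on C-5 the alkynyl 3,5-dimethoxyphenyl ketone | COc1ccc([C@H]2c3c(OC)cc(OC)cc3[C@@H]3c4c(cc(OC)cc4[C@H]2[C@H](c2ccc(OC)cc2)[C@H]2c4cc(OC)cc5c4[C@@H](c4cc(OC)cc(OC)c4[C@H](c4ccc(OC)cc4)[C@H]2C#CC(=O)c2cc(OC)cc(OC)c2)[C@H](c2ccc(OC)cc2)O5)O[C@H]3c2ccc(OC)cc2)cc1
A6 | alternative 2 | 2-aroyl-3-methoxy-5-hydroxyphenyl derivative of the pentameric core | COc1ccc([C@H]2c3c(OC)cc(OC)cc3[C@@H]3c4c(cc(OC)cc4[C@H]2[C@H](c2ccc(OC)cc2)[C@H]2c4cc(OC)cc5c4[C@@H](c4cc(OC)cc(OC)c4[C@H](c4ccc(OC)cc4)[C@H]2c2cc(O)cc(OC)c2C(=O)c2cc(OC)cc(OC)c2)[C@H](c2ccc(OC)cc2)O5)O[C@H]3c2ccc(OC)cc2)cc1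
A7 | alternative 3 | seven-membered aryl ketone fused to the trans-dihydrobenzofuran (methyl ether analogue of 34) | O=C1Cc2cc(OC)cc3c2[C@@H](c2cc(OC)cc(OC)c21)[C@H](c1ccc(OC)cc1)O3
A8 | alternative 3 | (4-methoxyphenyl)diazomethane | COc1ccc(C=[N+]=[N-])cc1
A9 | alternative 3 | eight-membered α-aryl ketone fused to the trans-dihydrobenzofuran | O=C1Cc2cc(OC)cc3c2[C@@H](c2cc(OC)cc(OC)c2[C@@H]1c1ccc(OC)cc1)[C@H](c1ccc(OC)cc1)O3
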